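**Retrosynthetic overview**

1. Target ⇒ two-fold Cadiot–Chodkiewicz coupling (C5–C6 of each chain) of sn-1,2-bis(5-bromopent-4-ynoyl)glycerol with two equivalents of one terminal alkynyl trans-epoxide.
2. Glycerol stereocentre ⇒ chiral phosphoric acid-catalysed desymmetrising opening of achiral oxetan-3-yl 5-bromopent-4-ynoate by 5-bromopent-4-ynoic acid (new step; the oxetane is opened, not formed).
3. Alkynyl epoxide ⇒ Ohira–Bestmann homologation of a trans-2,3-epoxy aldehyde ⇒ amine-catalysed H2O2 epoxidation of (2E,7Z,9Z)-dodeca-2,7,9-trienal (sets C8/C9 of the acyl chain).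
4. Trienal ⇒ Grignard reagent + 3-(dimethylamino)acrolein; Z,Z-diene ⇒ double carbocupration of acetylene by an ethylcuprate, trapped with 1-chloro-3-iodopropane.
5. Ring order: the oxirane is the only ring formed (step 3, before the diyne is built) and is used twice in the last step.

**Assumptions**

- The SMILES is read as 1,2-di-O-[(8S,9S,13Z,15Z)-8,9-epoxyoctadeca-13,15-dien-4,6-diynoyl]-sn-glycerol, with glycerol C2 = S.
- The catalyst antipode in step 3 is taken from the usual steric-shielding model of diarylprolinol silyl ether iminium catalysis, not from a recalled literature assignment; it is checked at 10 by NaBH4 reduction and Mosher analysis. The sense of the new step 7 cannot be predicted and is fixed by a test run; both antipodes of both catalysts are commercial.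

**Route**

Step 1
Reactants: 1 acetylene; 2 ethyllithium; 3 1-chloro-3-iodopropane
Product: 5 (3Z,5Z)-9-chloronona-3,5-diene, via lithium bis[(1Z,3Z)-hexa-1,3-dien-1-yl]cuprate 4 (not isolated)
Conditions: 2 (2 equiv), CuBr·SMe2 (1 equiv), Et2O, −35 °C; 1, −50 → −10 °C; then 3, HMPA, P(OEt)3, −40 °C → rt; aq NH4Cl
Reagents that add atoms: none
Why: Two successive syn-carbocuprations of acetylene (Normant–Alexakis) give the Z,Z-dienylcuprate, which is alkylated with retention at the C–I bond only, leaving the chloride.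

Step 2
Reactants: 5 (3Z,5Z)-9-chloronona-3,5-diene; 6 (E)-3-(dimethylamino)prop-2-enal
Product: 9 (2E,7Z,9Z)-dodeca-2,7,9-trienal, via (4Z,6Z)-nona-4,6-dien-1-ylmagnesium chloride 7 (not isolated), via chloromagnesium (1E,7Z,9Z)-1-(dimethylamino)dodeca-1,7,9-trien-3-olate 8 (not isolated)
Conditions: Mg, THF, 50 °C; then 6, −10 °C → rt; 1 M HCl, 0 °C
Reagents that add atoms: none
Why: Grignard addition to the vinylogous formamide, then acid-induced loss of Me2NH, gives the (E)-enal (formyl-vinylation); 1,2- and 1,4-addition lead to the same enal.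

Step 3
Reactants: 9 (2E,7Z,9Z)-dodeca-2,7,9-trienal
Product: 10 (2R,3S)-3-[(4Z,6Z)-nona-4,6-dien-1-yl]oxirane-2-carbaldehyde
Conditions: (R)-2-{bis[3,5-bis(trifluoromethyl)phenyl][(trimethylsilyl)oxy]methyl}pyrrolidine (10 mol%), 35% aq H2O2 (1.3 equiv), CH2Cl2, rt
Reagents that add atoms: hydrogen peroxide, OO
Why: Iminium/enamine-catalysed nucleophilic epoxidation (Jørgensen epoxidation): the Ar2C(OTMS) group shields one face of the E-iminium, HOO– adds to C3 from the open face and the enamine closes on O–O to the trans-epoxide, setting C2 (R) and C3 (S); the unconjugated Z,Z-diene is inert to this nucleophilic oxidant.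

Step 4
Reactants: 10 (2R,3S)-3-[(4Z,6Z)-nona-4,6-dien-1-yl]oxirane-2-carbaldehyde
Product: 11 (2S,3S)-2-ethynyl-3-[(4Z,6Z)-nona-4,6-dien-1-yl]oxirane
Conditions: Bestmann–Ohira reagent (1.3 equiv), K2CO3, MeOH, 0 °C → rt
Reagents that add atoms: dimethyl (1-diazo-2-oxopropyl)phosphonate, COP(=O)(OC)C(=[N+]=[N-])C(C)=O
Why: Seyferth–Gilbert homologation (Ohira–Bestmann variant) turns CHO into C≡CH without touching either epoxide carbon spatially; the C2 descriptor changes from R to S only through CIP priorities, and 0 °C limits α-epimerisation.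

Step 5
Reactants: 12 pent-4-ynoic acid
Product: 13 5-bromopent-4-ynoic acid
Conditions: NBS (1.1 equiv), AgNO3 (10 mol%), acetone, rt, dark
Reagents that add atoms: N-bromosuccinimide, BrN1C(=O)CCC1=O
Why: Silver-catalysed electrophilic bromination of a terminal alkyne; the free acid is tolerated.

Step 6
Reactants: 13 5-bromopent-4-ynoic acid; 14 oxetan-3-ol
Product: 15 oxetan-3-yl 5-bromopent-4-ynoate
Conditions: EDC·HCl, DMAP (10 mol%), CH2Cl2, 0 °C → rt
Reagents that add atoms: none
Why: Steglich esterification of the secondary alcohol; the oxetane is stable to carbodiimide/DMAP and the product is achiral (prochiral CH2 pair).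

Step 7
Reactants: 15 oxetan-3-yl 5-bromopent-4-ynoate; 13 5-bromopent-4-ynoic acid (1.5 equiv)
Product: 16 (2S)-3-hydroxypropane-1,2-diyl bis(5-bromopent-4-ynoate)
Conditions: (R)-TRIP (10 mol%), 4 Å MS, PhCF3, 40 °C; filtration through boric acid-doped silica
Reagents that add atoms: none
Why: Proposed new method: chiral phosphoric acid-catalysed desymmetrising carboxylysis of a prochiral oxetan-3-yl ester, in which the acid catalyst H-bonds the oxetane oxygen and, as a hetero-dimer with the carboxylic acid, delivers the carboxylate by SN2 to one of the two enantiotopic CH2 groups, so the oxetane oxygen becomes the free sn-3 OH, the pre-existing ester sits on C2 and C2 becomes (S) with no by-product (if the C3 ester participates first, the dioxolan-2-ylium phosphate ion pair is opened by the carboxylate at its primary carbon, Prévost-type, to the same product); closest known reaction types are phosphoric acid-catalysed desymmetrising opening of 3-substituted oxetanes by S-, Cl- and internal O-nucleophiles and phosphoric acid-catalysed carboxylysis of meso-epoxides.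

Step 8
Reactants: 16 (2S)-3-hydroxypropane-1,2-diyl bis(5-bromopent-4-ynoate); 11 (2S,3S)-2-ethynyl-3-[(4Z,6Z)-nona-4,6-dien-1-yl]oxirane (2.5 equiv)
Product: 17 (2S)-3-hydroxypropane-1,2-diyl bis{7-[(2S,3S)-3-[(4Z,6Z)-nona-4,6-dien-1-yl]oxiran-2-yl]hepta-4,6-diynoate}
Conditions: CuCl (20 mol%), NH2OH·HCl (40 mol%), n-BuNH2 (3 equiv), degassed THF–H2O, −10 → 0 °C, slow addition of 16; pH 6 buffer; boric acid-doped silica, 0 °C
Reagents that add atoms: none
Why: Two-fold Cadiot–Chodkiewicz coupling (Cu(I) acetylide of 11 with each bromoalkyne) forms both C5–C6 bonds; no stereocentre is involved, and low temperature with limited amine suppresses 1,2→1,3 acyl shift.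

**Compound list**

1 | acetylene | C#C | starting material
2 | ethyllithium | [Li]CC | starting material
3 | 1-chloro-3-iodopropane | ClCCCI | starting material
4 | lithium bis[(1Z,3Z)-hexa-1,3-dien-1-yl]cuprate | [Li+].CC/C=C\C=C/[Cu-]/C=C\C=C/CC | intermediate
5 | (3Z,5Z)-9-chloronona-3,5-diene | CC/C=C\C=C/CCCCl | intermediate
6 | (E)-3-(dimethylamino)prop-2-enal | CN(C)/C=C/C=O | starting material
7 | (4Z,6Z)-nona-4,6-dien-1-ylmagnesium chloride | CC/C=C\C=C/CCC[Mg]Cl | intermediate
8 | chloromagnesium (1E,7Z,9Z)-1-(dimethylamino)dodeca-1,7,9-trien-3-olate (racemic at C3) | CC/C=C\C=C/CCCC(O[Mg]Cl)/C=C/N(C)C | intermediate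
9 | (2E,7Z,9Z)-dodeca-2,7,9-trienal | CC/C=C\C=C/CCC/C=C/C=O | intermediate
10 | (2R,3S)-3-[(4Z,6Z)-nona-4,6-dien-1-yl]oxirane-2-carbaldehyde | O=C[C@@H]1O[C@H]1CCC/C=C\C=C/CC | intermediate
11 | (2S,3S)-2-ethynyl-3-[(4Z,6Z)-nona-4,6-dien-1-yl]oxirane | C#C[C@@H]1O[C@H]1CCC/C=C\C=C/CC | intermediate
12 | pent-4-ynoic acid | C#CCCC(=O)O | starting material
13 | 5-bromopent-4-ynoic acid | BrC#CCCC(=O)O | intermediate
14 | oxetan-3-ol | OC1COC1 | starting material
15 | oxetan-3-yl 5-bromopent-4-ynoate | BrC#CCCC(=O)OC1COC1 | intermediate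
16 | (2S)-3-hydroxypropane-1,2-diyl bis(5-bromopent-4-ynoate) | BrC#CCCC(=O)OC[C@H](CO)OC(=O)CCC#CBr | intermediate
17 | (2S)-3-hydroxypropane-1,2-diyl bis{7-[(2S,3S)-3-[(4Z,6Z)-nona-4,6-dien-1-yl]oxiran-2-yl]hepta-4,6-diynoate} | CC/C=C\C=C/CCC[C@@H]1O[C@H]1C#CC#CCCC(=O)OC[C@H](CO)OC(=O)CCC#CC#C[C@@H]1O[C@H]1CCC/C=C\C=C/CC | target

**Step count and risks**

Total steps: 8. Longest linear sequence: 5 (steps 1, 2, 3, 4, 8).

Steps most likely to fail:

Step 7 (the proposed new reaction). The deactivated 3-acyloxy-oxetane may open slowly, the enantioselectivity is unknown, and acid-promoted 1,2→1,3 acyl shift or ortho-ester formation could erode the ee. The fallback uses known chemistry, sets out from 13 and comes back at 16. Glycerol is desymmetrised by scaffolding-catalysed enantioselective silylation (TESCl, chiral imidazole–oxazolidine scaffolding catalyst, amine base, THF) to (R)-3-[(triethylsilyl)oxy]propane-1,2-diol F1. F1 is esterified with 13 (2.2 equiv, EDC·HCl, DMAP) to (2R)-3-[(triethylsilyl)oxy]propane-1,2-diyl bis(5-bromopent-4-ynoate) F2. F2 is desilylated with HF·pyridine in THF/pyridine at 0 °C to give 16.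

Step 8. The amine medium may cause acyl shift or partial aminolysis of the free-OH diester, and the double coupling may stall at the mono-coupled stage or give bromoalkyne homocoupling. The fallback moves the coupling before the esterification; it sets out from 11 and 13 and comes back at 17. Cadiot–Chodkiewicz coupling of 11 with 13 (CuCl, NH2OH·HCl, aq EtNH2, MeOH, 0 °C) gives 7-[(2S,3S)-3-[(4Z,6Z)-nona-4,6-dien-1-yl]oxiran-2-yl]hepta-4,6-diynoic acid F3. F3 (2.2 equiv) is esterified with (R)-3-[(triethylsilyl)oxy]propane-1,2-diol F1 (made as above; EDC·HCl, DMAP) to (2R)-3-[(triethylsilyl)oxy]propane-1,2-diyl bis{7-[(2S,3S)-3-[(4Z,6Z)-nona-4,6-dien-1-yl]oxiran-2-yl]hepta-4,6-diynoate} F4. Buffered HF·pyridine at 0 °C then gives 17.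

Step 2. The Grignard reagent may form sluggishly from the chloride, and the enal yield from the vinylogous amide may be low. The fallback avoids the Grignard reagent; it sets out from 4 and comes back at 9. Cuprate 4 is alkylated with 2-(3-iodopropyl)-1,3-dioxolane (HMPA, −40 °C → rt) to 2-[(4Z,6Z)-nona-4,6-dien-1-yl]-1,3-dioxolane F5. Mild aqueous acid (PPTS, acetone/H2O) gives (5Z,7Z)-deca-5,7-dienal F6. Wittig reaction of F6 with (triphenylphosphoranylidene)acetaldehyde (toluene, 80 °C) gives 9.

**Further compounds**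

F1 | step 7 | (R)-3-[(triethylsilyl)oxy]propane-1,2-diol | OC[C@H](CO[Si](CC)(CC)CC)O
F2 | step 7 | (2R)-3-[(triethylsilyl)oxy]propane-1,2-diyl bis(5-bromopent-4-ynoate) | BrC#CCCC(=O)OC[C@H](CO[Si](CC)(CC)CC)OC(=O)CCC#CBr
F3 | step 8 | 7-[(2S,3S)-3-[(4Z,6Z)-nona-4,6-dien-1-yl]oxiran-2-yl]hepta-4,6-diynoic acid | OC(=O)CCC#CC#C[C@@H]1O[C@H]1CCC/C=C\C=C/CC
F4 | step 8 | (2R)-3-[(triethylsilyl)oxy]propane-1,2-diyl bis{7-[(2S,3S)-3-[(4Z,6Z)-nona-4,6-dien-1-yl]oxiran-2-yl]hepta-4,6-diynoate} | CC/C=C\C=C/CCC[C@@H]1O[C@H]1C#CC#CCCC(=O)OC[C@H](CO[Si](CC)(CC)CC)OC(=O)CCC#CC#C[C@@H]1O[C@H]1CCC/C=C\C=C/CC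
F5 | step 2 | 2-[(4Z,6Z)-nona-4,6-dien-1-yl]-1,3-dioxolane | CC/C=C\C=C/CCCC1OCCO1
F6 | step 2 | (5Z,7Z)-deca-5,7-dienal | CC/C=C\C=C/CCCC=O
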